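**Strategy.** The target is catechin-(4α→8)-gallocatechin-(4β→8)-catechin (units T, M, L). Ring C of M is the point of disconnection: its O1–C8a–C4a–C4 array is taken as an o-quinone methide whose C4 already carries ring A of L and whose C8 carries T, and C2–C3 with O3 as a benzyloxyacetyl unit. One isothiourea-catalysed Michael addition–lactonisation forms C3–C4 and O1–C2, closes ring C as a dihydrocoumarin and sets the unusual 3,4-cis pair. The precursor is a T-substituted 3,5-bis(benzyloxy)phenol bearing an ortho aryl(tosyl)methyl group. Ring B of M is added afterwards at C2.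

Key step: step 10

**Remarks on the chemistry**

- Structure: T and L are (2R,3S)-catechin units and M is a (2R,3S)-gallocatechin unit. The T–M bond is 3,4-trans (4α) and the M–L bond is 3,4-cis (4β), so M is 2,3-trans-3,4-cis.
- Geometry: in the E o-quinone methide, ring A of L is anti to the carbonyl oxygen on C8a and therefore lies on the C5 side, beside the 5-benzyloxy group. The isomer with that ring turned away from the 5-benzyloxy group is Z and would give the trans lactone through the same transition-state shape. The route relies on the E form.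
- Precursor design: O1–H is the only free hydroxyl; every other oxygen, including O3 of T and L, is a benzyl ether. The sulfone is used as both C4 epimers, and the quinone methide is formed before the acyl chloride is added.
- Assumption: (2S,3R)-HyperBTM, p-toluenesulfinic acid and 5-bromo-1,2,3-tris(benzyloxy)benzene are purchased.
- Abbreviations: Bn = benzyl. "T" = the penta-O-benzyl-(2R,3S)-catechin-4-yl group, bonded through C4 trans to 3-OBn and cis to the C2 aryl (4α). "L" = the penta-O-benzyl-(2R,3S)-catechin-8-yl group. Compounds containing interflavan bonds are expected to exist as rotamers.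

**Route**

Step 1
Reactants: 1 (+)-catechin
Product: 2 5,7,3',4'-tetra-O-benzyl-(+)-catechin [(2R,3S)-5,7-bis(benzyloxy)-2-[3,4-bis(benzyloxy)phenyl]chroman-3-ol]
Conditions: BnBr (4.4 equiv), K2CO3, DMF, 0 °C → rt
Reagents that add atoms: benzyl bromide, BrCc1ccccc1
Why: Williamson etherification in which K2CO3 deprotonates only the four phenols, so they are O-benzylated while the secondary 3-OH stays free and the mild base limits C-benzylation of ring A; no stereocentre is touched.

Step 2
Reactants: 2 5,7,3',4'-tetra-O-benzyl-(+)-catechin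
Product: 3 penta-O-benzyl-(+)-catechin [(2R,3S)-3,5,7-tris(benzyloxy)-2-[3,4-bis(benzyloxy)phenyl]chroman]
Conditions: NaH, BnBr, DMF, 0 °C → rt
Reagents that add atoms: benzyl bromide, BrCc1ccccc1
Why: Williamson etherification of the remaining secondary alcohol through its sodium alkoxide removes the last acidic proton, so the later organolithium, acyl chloride and Lewis acid steps meet only benzyl ethers; C2 and C3 are unaffected.

Step 3
Reactants: 3 penta-O-benzyl-(+)-catechin
Product: 4 8-bromo-penta-O-benzyl-(+)-catechin (bromide of unit L)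
Conditions: NBS (1.0 equiv), CH2Cl2, −78 °C → rt
Reagents that add atoms: N-bromosuccinimide, O=C1CCC(=O)N1Br
Why: Electrophilic aromatic bromination, in which C8 of the phloroglucinol-type ring A is the most reactive position of benzylated catechins, so one equivalent of NBS at low temperature should give the 8-bromide that later becomes the C8 nucleophile of L.

Step 4
Reactants: 3 penta-O-benzyl-(+)-catechin
Product: 5 4-(2-ethoxyethoxy)-penta-O-benzyl-(+)-catechin (both C4 epimers)
Conditions: DDQ (2 equiv), EtOCH2CH2OH (5 equiv), CH2Cl2, rt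
Reagents that add atoms: 2-ethoxyethanol, CCOCCO
Why: Benzylic C–H oxidation in which DDQ abstracts hydride from C4 (cation stabilised by the 5,7-dioxygenated ring A) and the alcohol traps it as an ether that ionises again with a Lewis acid; the C4 epimer composition is irrelevant because C4 becomes planar in step 5.

Step 5
Reactants: 5 4-(2-ethoxyethoxy)-penta-O-benzyl-(+)-catechin; 6 phloroglucinol (6 equiv)
Product: 7 2-T-benzene-1,3,5-triol [4α-(2,4,6-trihydroxyphenyl)-penta-O-benzylcatechin, 3,4-trans]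
Conditions: BF3·OEt2 (1.5 equiv), THF–CH2Cl2 (1:4), −40 → 0 °C
Reagents that add atoms: none
Why: Friedel–Crafts alkylation in which BF3·OEt2 ionises the C4 ether and excess phloroglucinol (far more nucleophilic than ring A of 5, so self-condensation is suppressed) attacks C4 anti to the 3-benzyloxy group, setting the 3,4-trans (4α) stereocentre of T.

Step 6
Reactants: 7 2-T-benzene-1,3,5-triol
Product: 9 2,4,6-trihydroxy-3-T-benzaldehyde, via aryl iminium chloride 8 (not isolated)
Conditions: POCl3 (1.2 equiv), DMF (3 equiv), EtOAc, 0 °C → rt; then H2O, 50 °C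
Reagents that add atoms: N,N-dimethylformamide, CN(C)C=O; water, O
Why: Vilsmeier–Haack formylation, in which the free trihydroxyphenyl ring is much more nucleophilic than the benzylated rings and its two open positions are equivalent, so one equivalent of chloroiminium reagent should give a single iminium salt that water hydrolyses to the aldehyde.

Step 7
Reactants: 9 2,4,6-trihydroxy-3-T-benzaldehyde
Product: 10 4,6-bis(benzyloxy)-2-hydroxy-3-T-benzaldehyde
Conditions: BnBr (2.05 equiv), K2CO3 (2.2 equiv), DMF, 0 °C → rt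
Reagents that add atoms: benzyl bromide, BrCc1ccccc1
Why: Williamson etherification under mild base should take the hydroxyl para to the formyl group (most acidic, not chelated) and then the ortho hydroxyl next to C–H, while the hydroxyl between the formyl group and the bulky T group is hydrogen-bonded to C=O and shielded, and stays free as the future O1.

Step 8
Reactants: 4 8-bromo-penta-O-benzyl-(+)-catechin (1.3 equiv); 10 4,6-bis(benzyloxy)-2-hydroxy-3-T-benzaldehyde
Product: 13 [4,6-bis(benzyloxy)-2-hydroxy-3-T-phenyl](L)methanol (both carbinol epimers), via aryllithium 11 (not isolated), via sodium phenoxide 12 (not isolated)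
Conditions: 4, t-BuLi (2.0 equiv), THF, −78 °C; 10 pre-treated with NaH (1.0 equiv), THF, 0 °C, added at −78 → −20 °C; aq NH4Cl
Reagents that add atoms: none
Why: Bromine–lithium exchange followed by 1,2-addition of the aryllithium to the aldehyde, whose phenol is masked beforehand as its sodium phenoxide so that no aryllithium is consumed by proton transfer; the new carbinol centre forms as a mixture, which is harmless because it becomes planar in step 10.

Step 9
Reactants: 13 [4,6-bis(benzyloxy)-2-hydroxy-3-T-phenyl](L)methanol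
Product: 14 3,5-bis(benzyloxy)-2-[L(p-tolylsulfonyl)methyl]-6-T-phenol (both C4 epimers)
Conditions: p-TolSO2H (3 equiv), CH2Cl2, 0 °C → rt
Reagents that add atoms: p-toluenesulfinic acid, Cc1ccc(cc1)S(=O)O
Why: Acid-promoted SN1 substitution in which the doubly electron-rich ortho-hydroxybenzhydrol ionises under the mildly acidic sulfinic acid and sulfinate adds through sulfur to give the sulfone, a standard base-triggered o-quinone methide precursor.

Step 10
Reactants: 14 3,5-bis(benzyloxy)-2-[L(p-tolylsulfonyl)methyl]-6-T-phenol; 15 benzyloxyacetyl chloride (3 equiv)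
Product: 18 (3S)-cis-3,5,7-tris(benzyloxy)-4-L-8-T-3,4-dihydrocoumarin, via o-quinone methide 16 (not isolated), via ammonium enolate 17 (not isolated)
Conditions: Cs2CO3 (4 equiv), CH2Cl2, 0 °C, 30 min; then (2S,3R)-HyperBTM (20 mol %), i-Pr2NEt (0.5 equiv), 15 (slow addition), −40 °C; pH 7 phosphate buffer, 0 °C
Reagents that add atoms: none
Why: Cs2CO3 removes the O1 proton of 14 and sulfinate is expelled to give o-quinone methide 16 of ring A of M, while the isothiourea is acylated by 15 and deprotonated to the Z ammonium enolate 17, whose oxygen sits syn to sulfur so that the catalyst phenyl group covers one face. The enolate carbon (C3) adds to C4 of 16 and the liberated phenoxide O1 then attacks the acyl ammonium carbon C2 in a 6-exo-trig lactonisation that closes ring C of M and releases the catalyst; this is the known isothiourea-catalysed Michael addition–lactonisation (formal [4+2]) of ammonium enolates with o-quinone methides made in situ from sulfones, applied here to an alkoxy enolate and a very large partner. C3 is controlled by the catalyst: by the accepted shielding model the (2S,3R) enantiomer leaves open the enolate face that gives 3S (its mirror image is equally available should a model reaction show the opposite sense). C4 is controlled relative to C3 by the close-packed arrangement in which the acyl carbon lies over O1 and the catalyst points outward, which from the E quinone methide (ring A of L on the C5 side, twisted out of plane) should give the 3,4-cis lactone; the earlier configuration of C4 is erased in the planar intermediate. The step needs enolate-face control, cis selectivity and C–C bond formation ahead of O-acylation: the catalyst supplies the first, the E geometry and the tethered ring closure the second, and prior formation of 16 with slow addition of 15, helped by the T group flanking O1, the third. Work-up is cold and neutral and 18 is reduced at once, because C3 of the aryl lactone can epimerise.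

Step 11
Reactants: 18 (3S)-cis-3,5,7-tris(benzyloxy)-4-L-8-T-3,4-dihydrocoumarin
Product: 20 (3S)-cis-2-acetoxy-3,5,7-tris(benzyloxy)-4-L-8-T-chroman (anomeric mixture at C2), via aluminium hemiacetal 19 (not isolated)
Conditions: i-Bu2AlH (1.5 equiv), CH2Cl2, −78 °C; then pyridine, DMAP, Ac2O, −78 → −20 °C
Reagents that add atoms: acetic anhydride, CC(=O)OC(C)=O
Why: Reductive acetylation of a lactone, in which i-Bu2AlH adds once to the aryl lactone at −78 °C and the stable aluminium hemiacetal is acetylated in the same flask, so the free lactol and its open hydroxy aldehyde (where C3 could epimerise or over-reduction begin) never form; the C2 anomer mixture is inconsequential.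

Step 12
Reactants: 20 (3S)-cis-2-acetoxy-3,5,7-tris(benzyloxy)-4-L-8-T-chroman; 21 5-bromo-1,2,3-tris(benzyloxy)benzene (6 equiv)
Product: 24 hexadeca-O-benzyl catechin-(4α→8)-gallocatechin-(4β→8)-catechin, via aryllithium 22 (not isolated), via diarylzinc 23 (not isolated)
Conditions: 21, t-BuLi (2.0 equiv), THF, −78 °C; ZnBr2 (0.5 equiv), −78 → 0 °C; solvent switch to toluene; 20, BF3·OEt2 (2 equiv), toluene–CH2Cl2, −78 → −20 °C; aq NH4Cl
Reagents that add atoms: none
Why: Lewis-acid-mediated C-arylation of a lactol acetate (as in C-aryl glycoside synthesis), in which BF3·OEt2 ionises the acetate to the ring C oxocarbenium ion and the diarylzinc delivers ring B to C2 from the face opposite the cis-disposed 3-benzyloxy and 4-aryl (L) groups, setting C2 as 2,3-trans and 2,4-trans, the (2R) gallocatechin configuration.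

Step 13
Reactants: 24 hexadeca-O-benzyl catechin-(4α→8)-gallocatechin-(4β→8)-catechin
Product: 25 catechin-(4α→8)-gallocatechin-(4β→8)-catechin (CNP0302529.2)
Conditions: H2 (1 atm), Pd(OH)2/C, THF–MeOH–H2O, rt
Reagents that add atoms: none
Why: Catalytic hydrogenolysis should cleave all sixteen benzyl ethers in one operation without touching the C–C interflavan bonds or any stereocentre, giving the free polyphenol.

**Compound list**

1 | (+)-catechin | Oc1cc(O)c2c(c1)O[C@H](c1ccc(O)c(O)c1)[C@@H](O)C2 | starting material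
2 | 5,7,3',4'-tetra-O-benzyl-(+)-catechin | c9ccccc9COc1cc(OCc9ccccc9)c2c(c1)O[C@H](c1ccc(OCc9ccccc9)c(OCc9ccccc9)c1)[C@@H](O)C2 | intermediate
3 | penta-O-benzyl-(+)-catechin | c9ccccc9COc1cc(OCc9ccccc9)c2c(c1)O[C@H](c1ccc(OCc9ccccc9)c(OCc9ccccc9)c1)[C@@H](OCc9ccccc9)C2 | intermediate
4 | 8-bromo-penta-O-benzyl-(+)-catechin | c9ccccc9COc1cc(OCc9ccccc9)c2c(c1Br)O[C@H](c1ccc(OCc9ccccc9)c(OCc9ccccc9)c1)[C@@H](OCc9ccccc9)C2 | intermediate
5 | 4-(2-ethoxyethoxy)-penta-O-benzyl-(+)-catechin (C4 epimers) | c9ccccc9COc1cc(OCc9ccccc9)c2c(c1)O[C@H](c1ccc(OCc9ccccc9)c(OCc9ccccc9)c1)[C@@H](OCc9ccccc9)C2OCCOCC | intermediate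
6 | phloroglucinol | Oc1cc(O)cc(O)c1 | starting material
7 | 2-T-benzene-1,3,5-triol (4α-aryl, 3,4-trans) | c9ccccc9COc1cc(OCc9ccccc9)c2c(c1)O[C@H](c1ccc(OCc9ccccc9)c(OCc9ccccc9)c1)[C@@H](OCc9ccccc9)[C@@H]2c1c(O)cc(O)cc1O | intermediate
8 | N,N-dimethyl aryl iminium chloride of 7 | c9ccccc9COc1cc(OCc9ccccc9)c2c(c1)O[C@H](c1ccc(OCc9ccccc9)c(OCc9ccccc9)c1)[C@@H](OCc9ccccc9)[C@@H]2c1c(O)c(C=[N+](C)C)c(O)cc1O.[Cl-] | intermediate (not isolated)
9 | 2,4,6-trihydroxy-3-T-benzaldehyde | c9ccccc9COc1cc(OCc9ccccc9)c2c(c1)O[C@H](c1ccc(OCc9ccccc9)c(OCc9ccccc9)c1)[C@@H](OCc9ccccc9)[C@@H]2c1c(O)c(C=O)c(O)cc1O | intermediate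
10 | 4,6-bis(benzyloxy)-2-hydroxy-3-T-benzaldehyde | c9ccccc9COc1cc(OCc9ccccc9)c2c(c1)O[C@H](c1ccc(OCc9ccccc9)c(OCc9ccccc9)c1)[C@@H](OCc9ccccc9)[C@@H]2c1c(O)c(C=O)c(OCc9ccccc9)cc1OCc9ccccc9 | intermediate
11 | 8-lithio-penta-O-benzyl-(+)-catechin | c9ccccc9COc1cc(OCc9ccccc9)c2c(c1[Li])O[C@H](c1ccc(OCc9ccccc9)c(OCc9ccccc9)c1)[C@@H](OCc9ccccc9)C2 | intermediate (not isolated)
12 | sodium phenoxide of 10 | c9ccccc9COc1cc(OCc9ccccc9)c2c(c1)O[C@H](c1ccc(OCc9ccccc9)c(OCc9ccccc9)c1)[C@@H](OCc9ccccc9)[C@@H]2c1c([O-])c(C=O)c(OCc9ccccc9)cc1OCc9ccccc9.[Na+] | intermediate (not isolated)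
13 | [4,6-bis(benzyloxy)-2-hydroxy-3-T-phenyl](L)methanol (carbinol epimers) | c9ccccc9COc1cc(OCc9ccccc9)c2c(c1)O[C@H](c1ccc(OCc9ccccc9)c(OCc9ccccc9)c1)[C@@H](OCc9ccccc9)[C@@H]2c4c(OCc9ccccc9)cc(OCc9ccccc9)c(C(O)c1c(OCc9ccccc9)cc(OCc9ccccc9)c2c1O[C@H](c1ccc(OCc9ccccc9)c(OCc9ccccc9)c1)[C@@H](OCc9ccccc9)C2)c4O | intermediate
14 | 3,5-bis(benzyloxy)-2-[L(p-tolylsulfonyl)methyl]-6-T-phenol (C4 epimers; key-step precursor) | c9ccccc9COc1cc(OCc9ccccc9)c2c(c1)O[C@H](c1ccc(OCc9ccccc9)c(OCc9ccccc9)c1)[C@@H](OCc9ccccc9)[C@@H]2c4c(OCc9ccccc9)cc(OCc9ccccc9)c(C(S(=O)(=O)c5ccc(C)cc5)c1c(OCc9ccccc9)cc(OCc9ccccc9)c2c1O[C@H](c1ccc(OCc9ccccc9)c(OCc9ccccc9)c1)[C@@H](OCc9ccccc9)C2)c4O | intermediate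
15 | benzyloxyacetyl chloride | O=C(Cl)COCc1ccccc1 | starting material
16 | (E)-3,5-bis(benzyloxy)-6-(L-methylidene)-2-T-cyclohexa-2,4-dien-1-one (o-quinone methide) | c9ccccc9COc1cc(OCc9ccccc9)c2c(c1)O[C@H](c1ccc(OCc9ccccc9)c(OCc9ccccc9)c1)[C@@H](OCc9ccccc9)[C@@H]2C4=C(OCc9ccccc9)C=C(OCc9ccccc9)/C(=C\c1c(OCc9ccccc9)cc(OCc9ccccc9)c2c1O[C@H](c1ccc(OCc9ccccc9)c(OCc9ccccc9)c1)[C@@H](OCc9ccccc9)C2)C4=O | intermediate (not isolated)
17 | Z ammonium enolate of benzyloxyacetylated (2S,3R)-HyperBTM | CC(C)[C@@H]1CN2c3ccccc3SC2=[N+]([C@@H]1c1ccccc1)/C([O-])=C/OCc1ccccc1 | intermediate (not isolated)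
18 | (3S)-cis-3,5,7-tris(benzyloxy)-4-L-8-T-3,4-dihydrocoumarin | c9ccccc9COc1cc(OCc9ccccc9)c2c(c1)O[C@H](c1ccc(OCc9ccccc9)c(OCc9ccccc9)c1)[C@@H](OCc9ccccc9)[C@@H]2c1c(OCc9ccccc9)cc(OCc9ccccc9)c2c1OC(=O)[C@@H](OCc9ccccc9)[C@H]2c1c(OCc9ccccc9)cc(OCc9ccccc9)c2c1O[C@H](c1ccc(OCc9ccccc9)c(OCc9ccccc9)c1)[C@@H](OCc9ccccc9)C2 | intermediate
19 | diisobutylaluminium hemiacetal of 18 (C2 epimers) | c9ccccc9COc1cc(OCc9ccccc9)c2c(c1)O[C@H](c1ccc(OCc9ccccc9)c(OCc9ccccc9)c1)[C@@H](OCc9ccccc9)[C@@H]2c1c(OCc9ccccc9)cc(OCc9ccccc9)c2c1OC(O[Al](CC(C)C)CC(C)C)[C@@H](OCc9ccccc9)[C@H]2c1c(OCc9ccccc9)cc(OCc9ccccc9)c2c1O[C@H](c1ccc(OCc9ccccc9)c(OCc9ccccc9)c1)[C@@H](OCc9ccccc9)C2 | intermediate (not isolated)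
20 | (3S)-cis-2-acetoxy-3,5,7-tris(benzyloxy)-4-L-8-T-chroman (C2 anomers) | c9ccccc9COc1cc(OCc9ccccc9)c2c(c1)O[C@H](c1ccc(OCc9ccccc9)c(OCc9ccccc9)c1)[C@@H](OCc9ccccc9)[C@@H]2c1c(OCc9ccccc9)cc(OCc9ccccc9)c2c1OC(OC(C)=O)[C@@H](OCc9ccccc9)[C@H]2c1c(OCc9ccccc9)cc(OCc9ccccc9)c2c1O[C@H](c1ccc(OCc9ccccc9)c(OCc9ccccc9)c1)[C@@H](OCc9ccccc9)C2 | intermediate
21 | 5-bromo-1,2,3-tris(benzyloxy)benzene | Brc1cc(OCc2ccccc2)c(OCc2ccccc2)c(OCc2ccccc2)c1 | starting material
22 | 3,4,5-tris(benzyloxy)phenyllithium | [Li]c1cc(OCc2ccccc2)c(OCc2ccccc2)c(OCc2ccccc2)c1 | intermediate (not isolated)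
23 | bis[3,4,5-tris(benzyloxy)phenyl]zinc | c1(cc(OCc2ccccc2)c(OCc2ccccc2)c(OCc2ccccc2)c1)[Zn]c1cc(OCc2ccccc2)c(OCc2ccccc2)c(OCc2ccccc2)c1 | intermediate (not isolated)
24 | hexadeca-O-benzyl catechin-(4α→8)-gallocatechin-(4β→8)-catechin | c9ccccc9COc1cc(OCc9ccccc9)c2c(c1)O[C@H](c1ccc(OCc9ccccc9)c(OCc9ccccc9)c1)[C@@H](OCc9ccccc9)[C@@H]2c1c(OCc9ccccc9)cc(OCc9ccccc9)c2c1O[C@H](c1cc(OCc9ccccc9)c(OCc9ccccc9)c(OCc9ccccc9)c1)[C@@H](OCc9ccccc9)[C@H]2c1c(OCc9ccccc9)cc(OCc9ccccc9)c2c1O[C@H](c1ccc(OCc9ccccc9)c(OCc9ccccc9)c1)[C@@H](OCc9ccccc9)C2 | intermediate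
25 | catechin-(4α→8)-gallocatechin-(4β→8)-catechin (CNP0302529.2) | Oc1cc(O)c2c(c1)O[C@H](c1ccc(O)c(O)c1)[C@@H](O)[C@@H]2c1c(O)cc(O)c2c1O[C@H](c1cc(O)c(O)c(O)c1)[C@@H](O)[C@H]2c1c(O)cc(O)c2c1O[C@H](c1ccc(O)c(O)c1)[C@@H](O)C2 | target

**Step count and risk**

Total steps: 13. Longest linear sequence: 12 steps (steps 1, 2, 4–13 from (+)-catechin); step 3 is the side branch to the L bromide.

The three steps most likely to fail:

Step 10. The enolate may add to the wrong face or in the extended arrangement (trans lactone), the phenoxide may be O-acylated before the quinone methide forms, addition to the hindered electron-rich quinone methide may be slow, or C3 may epimerise under base. The fallback replaces catalyst control by auxiliary control and separates the two bond formations. It sets out from 14 and 15. Acylation of (R)-4-benzyl-1,3-oxazolidin-2-one with 15 (n-BuLi, THF, −78 °C) would give (R)-4-benzyl-3-(benzyloxyacetyl)-1,3-oxazolidin-2-one F1. Its chelated sodium Z enolate (NaN(SiMe3)2, THF, −78 °C, 2.2 equiv, one of which generates the quinone methide from 14) should add in Michael fashion from the face opposite the auxiliary benzyl group to give the open-chain imide phenol F2 with 3S configuration; the relative configuration at C4 would have to be established. Warming the phenoxide of F2 should bring about lactonisation onto the imide carbonyl with loss of the oxazolidinone, and the route is rejoined at 18.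

Step 12. The oxocarbenium ion may be too hindered for aryl transfer, may lose the C3 proton to an enol ether, may be attacked with poor facial selectivity, or the Lewis acid may ionise an interflavan bond. The fallback forms the C2–aryl bond on the open chain and closes ring C afterwards. It sets out from 18. Reduction with i-Bu2AlH (CH2Cl2, −78 °C) and aqueous work-up would give the lactol F3. Addition of 3,4,5-tris(benzyloxy)phenylmagnesium bromide (from 21 and Mg, excess, THF, −78 → 0 °C) to its hydroxy aldehyde form under chelation control by the α-benzyloxy group should give the syn benzylic carbinol F4. Mitsunobu cyclisation (PPh3, DIAD, THF, 0 °C) of phenol O1 onto the carbinol carbon with inversion would close ring C with 2,3-trans configuration, and the route is rejoined at 24.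

Step 7. Discrimination among the three hydroxyls may be incomplete, giving regioisomeric or over-benzylated ethers. The fallback builds the substitution pattern from a phenol that already carries the two benzyl ethers. It sets out from 5. Friedel–Crafts alkylation of 3,5-bis(benzyloxy)phenol with 5 (BF3·OEt2, CH2Cl2, −78 °C) would give the ortho-alkylated 3,5-bis(benzyloxy)-2-T-phenol F5, to be separated from its para isomer. Magnesium-mediated ortho-formylation (MgCl2, Et3N, paraformaldehyde, MeCN, reflux), which is specific for the position ortho to a free phenol, should then install the aldehyde at the only open ortho carbon, and the route is rejoined at 10.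

**Further compounds**

F1 | step 10 | (R)-4-benzyl-3-(benzyloxyacetyl)-1,3-oxazolidin-2-one | O=C1OC[C@@H](Cc2ccccc2)N1C(=O)COCc1ccccc1
F2 | step 10 | open-chain Michael adduct: (R)-4-benzyl-3-[(2S)-2-benzyloxy-3-(4,6-bis(benzyloxy)-2-hydroxy-3-T-phenyl)-3-L-propanoyl]-1,3-oxazolidin-2-one, configured as in 18 | c9ccccc9COc1cc(OCc9ccccc9)c2c(c1)O[C@H](c1ccc(OCc9ccccc9)c(OCc9ccccc9)c1)[C@@H](OCc9ccccc9)[C@@H]2c4c(OCc9ccccc9)cc(OCc9ccccc9)c([C@H](c1c(OCc9ccccc9)cc(OCc9ccccc9)c2c1O[C@H](c1ccc(OCc9ccccc9)c(OCc9ccccc9)c1)[C@@H](OCc9ccccc9)C2)[C@H](OCc9ccccc9)C(=O)N5C(=O)OC[C@H]5Cc6ccccc6)c4O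
F3 | step 12 | (3S)-cis-3,5,7-tris(benzyloxy)-4-L-8-T-chroman-2-ol (lactol, C2 anomers) | c9ccccc9COc1cc(OCc9ccccc9)c2c(c1)O[C@H](c1ccc(OCc9ccccc9)c(OCc9ccccc9)c1)[C@@H](OCc9ccccc9)[C@@H]2c1c(OCc9ccccc9)cc(OCc9ccccc9)c2c1OC(O)[C@@H](OCc9ccccc9)[C@H]2c1c(OCc9ccccc9)cc(OCc9ccccc9)c2c1O[C@H](c1ccc(OCc9ccccc9)c(OCc9ccccc9)c1)[C@@H](OCc9ccccc9)C2
F4 | step 12 | syn benzylic carbinol: 2-benzyloxy-3-(4,6-bis(benzyloxy)-2-hydroxy-3-T-phenyl)-3-L-1-[3,4,5-tris(benzyloxy)phenyl]propan-1-ol | c9ccccc9COc1cc(OCc9ccccc9)c2c(c1)O[C@H](c1ccc(OCc9ccccc9)c(OCc9ccccc9)c1)[C@@H](OCc9ccccc9)[C@@H]2c4c(OCc9ccccc9)cc(OCc9ccccc9)c([C@H](c1c(OCc9ccccc9)cc(OCc9ccccc9)c2c1O[C@H](c1ccc(OCc9ccccc9)c(OCc9ccccc9)c1)[C@@H](OCc9ccccc9)C2)[C@H](OCc9ccccc9)[C@@H](O)c1cc(OCc9ccccc9)c(OCc9ccccc9)c(OCc9ccccc9)c1)c4O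
F5 | step 7 | 3,5-bis(benzyloxy)-2-T-phenol | c9ccccc9COc1cc(OCc9ccccc9)c2c(c1)O[C@H](c1ccc(OCc9ccccc9)c(OCc9ccccc9)c1)[C@@H](OCc9ccccc9)[C@@H]2c1c(O)cc(OCc9ccccc9)cc1OCc9ccccc9
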